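**Retrosynthetic overview**
- Ring A has four neighbouring substituted carbons, C6 (aryloxy), C1 (CO2H), C2 (OMe) and C3 (side chain), followed by two neighbouring CH carbons, C4 and C5. This pattern is cut into a two-carbon piece C6–C1 (a 3-aryloxypropiolate) and a four-carbon piece C2–C5 (a 2-substituted 1-methoxy-1-silyloxybutadiene).
- Bonds C5–C6 and C1–C2 are made together in a Diels–Alder benzannulation. Loss of methanol and silicon leaves the C2 phenol, which is methylated, and fluoride then frees the acid and all hydroxyls.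
- The diene comes from an Evans syn-aldol of an N-crotonyl oxazolidinone with 3-methyl-3-(triethylsilyloxy)butanal. This sets the only stereocentre, the (S) carbinol, before ring A exists.
- The alkyne comes from a differentiated ring B phenol through its dichlorovinyl ether, so the crowded aryl–O bond is in place before ring closure and no diaryl ether coupling is needed.
- Ring order: ring B is bought (creosol); ring A is the only ring formed, in step 15.

Key step: step 15

Remark (numbering, abbreviations, assumption): ring A is numbered C1 (carboxyl carbon) to C6 (aryloxy carbon) and ring B from its ether carbon C1'. TES = triethylsilyl, TBS = tert-butyldimethylsilyl, SEM = [2-(trimethylsilyl)ethoxy]methyl, TMSE = 2-(trimethylsilyl)ethyl. ArB = 2-(TBSO-methyl)-4-methyl-6-(SEM-oxy)phenyl. Chloroformate 25 is taken as a catalogue reagent.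

**Step 1**
Reactants: 1 3-methylbutane-1,3-diol
Product: 2 3-methyl-1,3-bis(triethylsilyloxy)butane
Conditions: Et3SiOTf (2.3 equiv), 2,6-lutidine, CH2Cl2, 0 °C
Reagents that add atoms: triethylsilyl trifluoromethanesulfonate, CC[Si](CC)(CC)OS(=O)(=O)C(F)(F)F
Why: Exhaustive O-silylation with a silyl triflate and a hindered pyridine base covers the primary and the tertiary hydroxyl alike, so the two alcohols need not be told apart at this stage.

**Step 2**
Reactants: 2 3-methyl-1,3-bis(triethylsilyloxy)butane
Product: 3 3-methyl-3-(triethylsilyloxy)butanal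
Conditions: (COCl)2, DMSO, CH2Cl2, −78 to −40 °C; Et3N, −78 to 0 °C
Reagents that add atoms: none
Why: In the direct Swern oxidation of silyl ethers the chlorosulfonium salt engages only the unhindered primary TES ether, which is desilylated and oxidised in one operation while the tertiary TES ether stays, and the cold amine stage should hold back beta-elimination to the enal.

**Step 3**
Reactants: 4 (4R)-4-benzyl-1,3-oxazolidin-2-one; 5 (E)-but-2-enoyl chloride
Product: 7 (4R)-4-benzyl-3-[(E)-but-2-enoyl]-1,3-oxazolidin-2-one, via N-lithio oxazolidinone 6 (not isolated)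
Conditions: n-BuLi, THF, −78 °C; then 5, −78 to 0 °C
Reagents that add atoms: none
Why: N-Acylation of the lithiated oxazolidinone with an acid chloride is standard and at low temperature leaves the E-alkene conjugated.

**Step 4**
Reactants: 7 (4R)-4-benzyl-3-[(E)-but-2-enoyl]-1,3-oxazolidin-2-one; 3 3-methyl-3-(triethylsilyloxy)butanal
Product: 10 (4R)-4-benzyl-3-[(2R,3S)-2-ethenyl-3-hydroxy-5-methyl-5-(triethylsilyloxy)hexanoyl]-1,3-oxazolidin-2-one, via boron dienolate 8 (not isolated), via boron aldolate 9 (not isolated)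
Conditions: Bu2BOTf, Et3N, CH2Cl2, −78 to 0 °C; 3, −78 to 0 °C; pH 7 buffer, MeOH, 30% H2O2, 0 °C
Reagents that add atoms: none
Why: In this Evans syn-aldol reaction gamma-deprotonation gives the Z(O) boron dienolate, which reacts at its alpha carbon through a Zimmerman–Traxler chair whose face is fixed by the (R)-benzyl group, so the (2R,3S) syn adduct should form, C3 being the future (S) carbinol carbon of the target.

**Step 5**
Reactants: 10 (4R)-4-benzyl-3-[(2R,3S)-2-ethenyl-3-hydroxy-5-methyl-5-(triethylsilyloxy)hexanoyl]-1,3-oxazolidin-2-one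
Product: 11 methyl (2R,3S)-2-ethenyl-3-hydroxy-5-methyl-5-(triethylsilyloxy)hexanoate
Conditions: Mg(OMe)2, MeOH–CH2Cl2, 0 °C; aq NH4Cl
Reagents that add atoms: magnesium methoxide, C[O-].C[O-].[Mg+2]
Why: Chelation-assisted methanolysis of the N-acyl oxazolidinone attacks the exocyclic carbonyl of the free beta-hydroxy imide and keeps the aldolate bound to magnesium against retro-aldol cleavage, while any epimerisation or conjugation at C2 would be harmless because C2 becomes sp2 in step 7 and both isomers give the same dienolate.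

**Step 6**
Reactants: 11 methyl (2R,3S)-2-ethenyl-3-hydroxy-5-methyl-5-(triethylsilyloxy)hexanoate
Product: 12 methyl (2R,3S)-3-(tert-butyldimethylsilyloxy)-2-ethenyl-5-methyl-5-(triethylsilyloxy)hexanoate
Conditions: TBSOTf, 2,6-lutidine, CH2Cl2, −78 to 0 °C
Reagents that add atoms: tert-butyldimethylsilyl trifluoromethanesulfonate, CC(C)(C)[Si](C)(C)OS(=O)(=O)C(F)(F)F
Why: O-Silylation with a silyl triflate and lutidine covers the hindered secondary alcohol without breaking a bond at C3 and without disturbing the tertiary TES ether.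

**Step 7**
Reactants: 12 methyl (2R,3S)-3-(tert-butyldimethylsilyloxy)-2-ethenyl-5-methyl-5-(triethylsilyloxy)hexanoate
Product: 14 (1E)-2-[(1S)-1-(tert-butyldimethylsilyloxy)-3-methyl-3-(triethylsilyloxy)butyl]-1-methoxy-1-(trimethylsilyloxy)buta-1,3-diene, via lithium dienolate 13 (not isolated)
Conditions: LiN(iPr)2, Me3SiCl (internal quench), THF, −78 °C to rt; pentane, filtration under argon, used crude
Reagents that add atoms: chlorotrimethylsilane, C[Si](C)(C)Cl
Why: Silyl ketene acetal formation by kinetic removal of the doubly activated C2 hydrogen, followed by O-silylation of the fully substituted dienolate, should outrun E1cB loss of silanolate because the chlorosilane is already present; the carbinol carbon is untouched, and the ketene acetal geometry (drawn with vinyl cis to OSiMe3) has no consequence later.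

**Step 8**
Reactants: 15 2-methoxy-4-methylphenol (creosol)
Product: 16 2-hydroxy-3-methoxy-5-methylbenzaldehyde
Conditions: MgCl2, Et3N, (CH2O)n, MeCN, reflux; 1 M HCl
Reagents that add atoms: paraformaldehyde (as formaldehyde), C=O
Why: In the Casnati–Skattebøl ortho-formylation the magnesium phenoxide delivers formaldehyde to the only free ortho position, and a second formaldehyde accepts hydride to give the aldehyde.

**Step 9**
Reactants: 16 2-hydroxy-3-methoxy-5-methylbenzaldehyde
Product: 17 2,3-dihydroxy-5-methylbenzaldehyde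
Conditions: BBr3, CH2Cl2, −78 to 0 °C; H2O
Reagents that add atoms: none
Why: Lewis acid demethylation of an aryl methyl ether with BBr3 is routine on o-vanillin-type aldehydes and clears the oxygen for a group that can be removed at the end.

**Step 10**
Reactants: 17 2,3-dihydroxy-5-methylbenzaldehyde
Product: 19 2-hydroxy-5-methyl-3-{[2-(trimethylsilyl)ethoxy]methoxy}benzaldehyde, via disodium catecholate 18 (not isolated)
Conditions: NaH (2.2 equiv), THF–DMF, 0 °C; SEMCl (1.0 equiv), 0 °C to rt; aq NH4Cl
Reagents that add atoms: 2-(trimethylsilyl)ethoxymethyl chloride, C[Si](C)(C)CCOCCl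
Why: In this regioselective mono-O-alkylation of a catechol dianion the C3 oxide, neither conjugated with nor chelated to the formyl group, is the stronger nucleophile; an acetal-type group is used because a silyl group on this oxygen would migrate to the neighbouring phenoxide in step 13.

**Step 11**
Reactants: 19 2-hydroxy-5-methyl-3-{[2-(trimethylsilyl)ethoxy]methoxy}benzaldehyde
Product: 20 2-(hydroxymethyl)-4-methyl-6-{[2-(trimethylsilyl)ethoxy]methoxy}phenol
Conditions: NaBH4, THF–MeOH, 0 °C
Reagents that add atoms: none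
Why: Borohydride reduction of the aldehyde gives the benzylic alcohol and leaves the SEM acetal alone.

**Step 12**
Reactants: 20 2-(hydroxymethyl)-4-methyl-6-{[2-(trimethylsilyl)ethoxy]methoxy}phenol
Product: 21 2-(tert-butyldimethylsilyloxymethyl)-4-methyl-6-{[2-(trimethylsilyl)ethoxy]methoxy}phenol (ArB–OH)
Conditions: TBSCl (1.05 equiv), imidazole, CH2Cl2, 0 °C
Reagents that add atoms: tert-butyldimethylsilyl chloride, CC(C)(C)[Si](C)(C)Cl
Why: Chemoselective silylation of the primary benzylic alcohol of a salicyl alcohol is known, and here the phenol is shielded further by two ortho substituents.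

**Step 13**
Reactants: 21 ArB–OH; 22 trichloroethylene
Product: 24 ArB (E)-1,2-dichlorovinyl ether, via dichloroacetylene 23 (not isolated)
Conditions: 22 (2 equiv), K2CO3, DMF, 70 °C
Reagents that add atoms: none
Why: In the dichlorovinyl ether synthesis from trichloroethylene the base generates dichloroacetylene at low concentration, and the phenoxide adds to this small linear electrophile in an anti sense to give the E isomer, with the SEM and alkyl TBS ethers inert to carbonate.

**Step 14**
Reactants: 24 ArB (E)-1,2-dichlorovinyl ether; 25 2-(trimethylsilyl)ethyl chloroformate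
Product: 28 2-(trimethylsilyl)ethyl 3-(ArB-oxy)prop-2-ynoate, via chloroethynyl ether 26 (not isolated), via lithium aryloxyacetylide 27 (not isolated)
Conditions: n-BuLi (2.05 equiv), THF, −78 to −40 °C; 25, −78 °C; rapid filtration through Et3N-washed silica
Reagents that add atoms: none
Why: The dichlorovinyl ether route to ynol ethers (vinylic deprotonation with loss of LiCl, then chlorine–lithium exchange) gives the lithium acetylide, and its C-acylation with a chloroformate is the usual acetylide carboalkoxylation, fast enough at −78 °C to spare the SEM and TBS groups.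

**Step 15**
Reactants: 14 (1E)-2-[(1S)-1-(tert-butyldimethylsilyloxy)-3-methyl-3-(triethylsilyloxy)butyl]-1-methoxy-1-(trimethylsilyloxy)buta-1,3-diene (2 equiv); 28 2-(trimethylsilyl)ethyl 3-(ArB-oxy)prop-2-ynoate
Product: 30 2-(trimethylsilyl)ethyl 6-(ArB-oxy)-3-[(1S)-1-(tert-butyldimethylsilyloxy)-3-methyl-3-(triethylsilyloxy)butyl]-2-hydroxybenzoate, via cyclohexa-1,4-diene cycloadduct 29 (not isolated)
Conditions: PhMe (1 M), 110 °C, sealed tube, argon; then 5% aq citric acid, THF, 0 °C
Reagents that add atoms: none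
Why: Proposed new method: the CH2 terminus of ketene acetal diene 14 (largest HOMO coefficient) should bond to the aryloxy-bearing alkyne carbon of 28 (beta to the ester, largest LUMO coefficient) to make C5–C6, while the acetal carbon bonds to the ester-bearing alkyne carbon to make C1–C2, in a concerted but strongly asynchronous [4+2] cycloaddition that closes six-membered ring A from four diene carbons and two alkyne carbons. The closest known reaction type is the Diels–Alder benzannulation of 1-alkoxy-1-silyloxybuta-1,3-dienes with propiolates and acetylenedicarboxylates to salicylates; new here is the oxygen donor on the alkyne, which raises the LUMO and is answered by excess diene, high concentration, heat and a non-polar solvent that disfavours open zwitterions. Cycloadduct 29 is a cyclohexa-1,4-diene with a mixed methyl trimethylsilyl ketal at C2; dilute acid takes off silicon, methanol is expelled, and the cross-conjugated dienone tautomerises through a C5 hydrogen to the hydrogen-bonded phenol 30. The selectivity needed is regiochemical, acetal carbon next to ester carbon, and it is secured because the ester and the aryloxy group polarise the triple bond in the same sense, which matches the polarisation of the diene. The large substituent on the future C3 pushes the diene into its s-cis rotamer, the ketene acetal geometry and the transient ketal centre of 29 vanish on aromatisation, and no lasting stereocentre is created. The (S) carbinol carbon lies outside the reacting atoms and has no acidic hydrogen under neutral heating, so it should pass unchanged.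

**Step 16**
Reactants: 30 2-(trimethylsilyl)ethyl 6-(ArB-oxy)-3-[(1S)-1-(tert-butyldimethylsilyloxy)-3-methyl-3-(triethylsilyloxy)butyl]-2-hydroxybenzoate
Product: 31 2-(trimethylsilyl)ethyl 6-(ArB-oxy)-3-[(1S)-1-(tert-butyldimethylsilyloxy)-3-methyl-3-(triethylsilyloxy)butyl]-2-methoxybenzoate
Conditions: MeI, K2CO3, dry DMF, rt
Reagents that add atoms: iodomethane, CI
Why: Williamson O-methylation hits the only free acidic hydroxyl of the molecule, the small electrophile tolerates the two flanking groups, and dry carbonate leaves the alkyl silyl ethers, the SEM acetal and the TMSE ester intact.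

**Step 17**
Reactants: 31 2-(trimethylsilyl)ethyl 6-(ArB-oxy)-3-[(1S)-1-(tert-butyldimethylsilyloxy)-3-methyl-3-(triethylsilyloxy)butyl]-2-methoxybenzoate
Product: 32 3-[(1S)-1,3-dihydroxy-3-methylbutyl]-6-[2-hydroxy-6-(hydroxymethyl)-4-methylphenoxy]-2-methoxybenzoic acid (CNP0452050.2)
Conditions: Bu4NF (12 equiv), THF, 0 °C to rt; then DMPU, 50 °C; aq NH4Cl, 1 M HCl to pH 4
Reagents that add atoms: none
Why: Fluoride-induced global deprotection first fragments the TMSE ester at remote silicon (so the hindered carbonyl is irrelevant) and cleaves the three silyl ethers, and the slower SEM fragmentation unveils the ring B phenoxide only when ring A is already a deactivated carboxylate, which guards against lactonisation and Smiles-type aryl migration; no bond at the carbinol carbon is broken, so (S) is retained.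

**Compound list**
1 | 3-methylbutane-1,3-diol | CC(C)(O)CCO | starting material
2 | 3-methyl-1,3-bis(triethylsilyloxy)butane | CC(C)(CCO[Si](CC)(CC)CC)O[Si](CC)(CC)CC | intermediate
3 | 3-methyl-3-(triethylsilyloxy)butanal | CC(C)(CC=O)O[Si](CC)(CC)CC | intermediate
4 | (4R)-4-benzyl-1,3-oxazolidin-2-one | O=C1N[C@H](Cc2ccccc2)CO1 | starting material
5 | (E)-but-2-enoyl chloride (crotonyl chloride) | C/C=C/C(=O)Cl | starting material
6 | N-lithio (4R)-4-benzyl-1,3-oxazolidin-2-one | [Li]N1[C@H](Cc2ccccc2)COC1=O | intermediate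
7 | (4R)-4-benzyl-3-[(E)-but-2-enoyl]-1,3-oxazolidin-2-one | C/C=C/C(=O)N1[C@H](Cc2ccccc2)COC1=O | intermediate
8 | dibutylboron Z(O)-dienolate of 7 | C=C/C=C(\OB(CCCC)CCCC)N1[C@H](Cc2ccccc2)COC1=O | intermediate
9 | dibutylboron aldolate of 10 | C=C[C@@H](C(=O)N1[C@H](Cc2ccccc2)COC1=O)[C@@H](OB(CCCC)CCCC)CC(C)(C)O[Si](CC)(CC)CC | intermediate
10 | (4R)-4-benzyl-3-[(2R,3S)-2-ethenyl-3-hydroxy-5-methyl-5-(triethylsilyloxy)hexanoyl]-1,3-oxazolidin-2-one | C=C[C@@H](C(=O)N1[C@H](Cc2ccccc2)COC1=O)[C@@H](O)CC(C)(C)O[Si](CC)(CC)CC | intermediate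
11 | methyl (2R,3S)-2-ethenyl-3-hydroxy-5-methyl-5-(triethylsilyloxy)hexanoate | C=C[C@@H](C(=O)OC)[C@@H](O)CC(C)(C)O[Si](CC)(CC)CC | intermediate
12 | methyl (2R,3S)-3-(tert-butyldimethylsilyloxy)-2-ethenyl-5-methyl-5-(triethylsilyloxy)hexanoate | C=C[C@@H](C(=O)OC)[C@@H](O[Si](C)(C)C(C)(C)C)CC(C)(C)O[Si](CC)(CC)CC | intermediate
13 | lithium dienolate of 12 | C=C/C([C@@H](O[Si](C)(C)C(C)(C)C)CC(C)(C)O[Si](CC)(CC)CC)=C(/OC)O[Li] | intermediate
14 | (1E)-2-[(1S)-1-(tert-butyldimethylsilyloxy)-3-methyl-3-(triethylsilyloxy)butyl]-1-methoxy-1-(trimethylsilyloxy)buta-1,3-diene | C=C/C([C@@H](O[Si](C)(C)C(C)(C)C)CC(C)(C)O[Si](CC)(CC)CC)=C(/OC)O[Si](C)(C)C | intermediate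
15 | 2-methoxy-4-methylphenol (creosol) | COc1cc(C)ccc1O | starting material
16 | 2-hydroxy-3-methoxy-5-methylbenzaldehyde | COc1cc(C)cc(C=O)c1O | intermediate
17 | 2,3-dihydroxy-5-methylbenzaldehyde | Oc1cc(C)cc(C=O)c1O | intermediate
18 | disodium salt of 17 | [Na+].[Na+].[O-]c1cc(C)cc(C=O)c1[O-] | intermediate
19 | 2-hydroxy-5-methyl-3-{[2-(trimethylsilyl)ethoxy]methoxy}benzaldehyde | C[Si](C)(C)CCOCOc1cc(C)cc(C=O)c1O | intermediate
20 | 2-(hydroxymethyl)-4-methyl-6-{[2-(trimethylsilyl)ethoxy]methoxy}phenol | C[Si](C)(C)CCOCOc1cc(C)cc(CO)c1O | intermediate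
21 | 2-(tert-butyldimethylsilyloxymethyl)-4-methyl-6-{[2-(trimethylsilyl)ethoxy]methoxy}phenol | C[Si](C)(C)CCOCOc1cc(C)cc(CO[Si](C)(C)C(C)(C)C)c1O | intermediate
22 | trichloroethylene | ClC=C(Cl)Cl | starting material
23 | dichloroacetylene | ClC#CCl | intermediate
24 | (E)-1,2-dichlorovinyl ether of 21 | C[Si](C)(C)CCOCOc1cc(C)cc(CO[Si](C)(C)C(C)(C)C)c1O/C(Cl)=C\Cl | intermediate
25 | 2-(trimethylsilyl)ethyl chloroformate | C[Si](C)(C)CCOC(=O)Cl | starting material
26 | chloroethynyl ether of 21 | C[Si](C)(C)CCOCOc1cc(C)cc(CO[Si](C)(C)C(C)(C)C)c1OC#CCl | intermediate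
27 | lithium aryloxyacetylide from 24 | [Li]C#COc1c(OCOCC[Si](C)(C)C)cc(C)cc1CO[Si](C)(C)C(C)(C)C | intermediate
28 | 2-(trimethylsilyl)ethyl 3-[2-(tert-butyldimethylsilyloxymethyl)-4-methyl-6-{[2-(trimethylsilyl)ethoxy]methoxy}phenoxy]prop-2-ynoate | C[Si](C)(C)CCOC(=O)C#COc1c(OCOCC[Si](C)(C)C)cc(C)cc1CO[Si](C)(C)C(C)(C)C | intermediate
29 | 2-(trimethylsilyl)ethyl 2-(ArB-oxy)-5-[(1S)-1-(tert-butyldimethylsilyloxy)-3-methyl-3-(triethylsilyloxy)butyl]-6-methoxy-6-(trimethylsilyloxy)cyclohexa-1,4-diene-1-carboxylate (ketal carbon undefined) | COC1(O[Si](C)(C)C)C([C@@H](O[Si](C)(C)C(C)(C)C)CC(C)(C)O[Si](CC)(CC)CC)=CCC(Oc2c(OCOCC[Si](C)(C)C)cc(C)cc2CO[Si](C)(C)C(C)(C)C)=C1C(=O)OCC[Si](C)(C)C | intermediate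
30 | 2-(trimethylsilyl)ethyl 6-(ArB-oxy)-3-[(1S)-1-(tert-butyldimethylsilyloxy)-3-methyl-3-(triethylsilyloxy)butyl]-2-hydroxybenzoate | Oc1c([C@@H](O[Si](C)(C)C(C)(C)C)CC(C)(C)O[Si](CC)(CC)CC)ccc(Oc2c(OCOCC[Si](C)(C)C)cc(C)cc2CO[Si](C)(C)C(C)(C)C)c1C(=O)OCC[Si](C)(C)C | intermediate
31 | 2-(trimethylsilyl)ethyl 6-(ArB-oxy)-3-[(1S)-1-(tert-butyldimethylsilyloxy)-3-methyl-3-(triethylsilyloxy)butyl]-2-methoxybenzoate | COc1c([C@@H](O[Si](C)(C)C(C)(C)C)CC(C)(C)O[Si](CC)(CC)CC)ccc(Oc2c(OCOCC[Si](C)(C)C)cc(C)cc2CO[Si](C)(C)C(C)(C)C)c1C(=O)OCC[Si](C)(C)C | intermediate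
32 | 3-[(1S)-1,3-dihydroxy-3-methylbutyl]-6-[2-hydroxy-6-(hydroxymethyl)-4-methylphenoxy]-2-methoxybenzoic acid | COc1c([C@@H](O)CC(C)(C)O)ccc(Oc2c(O)cc(C)cc2CO)c1C(=O)O | target

**Total step count:** 17
**Longest linear sequence:** 10 steps (steps 8 to 17, from creosol 15)

**Steps most likely to fail**

**1. Step 15 (Diels–Alder benzannulation).**
- The donor-substituted alkyne may react too slowly.
- The diene could then be consumed by a 1,5-silyl shift from oxygen to its CH2 terminus, or by [2+2] addition at the ketene acetal double bond.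
- A stepwise pathway could also expel aryloxide from an open-chain intermediate (addition–elimination) instead of closing the ring.

The fallback uses known chemistry, sets out from diene 14 and phenol 21, and comes back at 31. Propiolic acid is esterified with 2-(trimethylsilyl)ethanol (DCC, DMAP, CH2Cl2) to 2-(trimethylsilyl)ethyl propiolate F1. This is brominated at the alkyne terminus (NBS, catalytic AgNO3, acetone) to 2-(trimethylsilyl)ethyl 3-bromopropiolate F2. 3-Halopropiolates are established Diels–Alder partners of oxygenated dienes. Heating F2 with 14 in toluene and the same acid work-up should give 2-(trimethylsilyl)ethyl 6-bromo-3-[(1S)-1-(tert-butyldimethylsilyloxy)-3-methyl-3-(triethylsilyloxy)butyl]-2-hydroxybenzoate F3. Methylation (MeI, K2CO3, DMF) gives the 2-methoxy bromide F4. An Ullmann-type ether synthesis with 21 (CuI, picolinic acid, K3PO4, DMSO, 90 °C), helped by the ortho ester, then forms the diaryl ether 31.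

**2. Step 14 (aryloxypropiolate).**
- The lithium aryloxyacetylide may fragment with loss of aryloxide.
- Butyllithium may add to the alkynyl ether.
- The push–pull alkyne may hydrate during isolation.

The fallback avoids organolithium chemistry, sets out from phenol 21, and comes back at 28. Commercial 3,3-dichloroacrylic acid is esterified with 2-(trimethylsilyl)ethanol (DCC, DMAP) to 2-(trimethylsilyl)ethyl 3,3-dichloroacrylate F5. Phenol 21 with K2CO3 in DMF replaces the chloride trans to the ester by vinylic addition–elimination, giving 2-(trimethylsilyl)ethyl (Z)-3-(ArB-oxy)-3-chloroacrylate F6. A second substitution is held back by the hindered phenol. LiN(SiMe3)2 in THF at −78 °C then removes HCl by anti elimination, the way halo enol ethers are turned into ynol ethers, to give 28.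

**3. Step 7 (vinylketene acetal).**
- The lithium dienolate may lose silanolate by E1cB elimination.
- Silylation may occur on carbon instead of oxygen.

The fallback ties the carbinol oxygen into a ring, sets out from aldol adduct 10, and comes back at target 32. LiOH/H2O2 (THF–H2O, 0 °C) gives (2R,3S)-2-ethenyl-3-hydroxy-5-methyl-5-(triethylsilyloxy)hexanoic acid F7. 2-Methoxypropene with catalytic PPTS in CH2Cl2 closes (5R,6S)-5-ethenyl-2,2-dimethyl-6-[2-methyl-2-(triethylsilyloxy)propyl]-1,3-dioxan-4-one F8. In the enolate of F8 the beta C–O bond lies in the ring, near the nodal plane of the pi system, so elimination is stereoelectronically disfavoured, and dioxanone enolates of this kind persist at −78 °C. LiN(iPr)2 and Me3SiCl then give (4S)-5-ethenyl-2,2-dimethyl-4-[2-methyl-2-(triethylsilyloxy)propyl]-6-(trimethylsilyloxy)-4H-1,3-dioxine F9. Cycloaddition with 28 as in step 15, followed by acid work-up with loss of acetone, should give 2-(trimethylsilyl)ethyl 6-(ArB-oxy)-2-hydroxy-3-[(1S)-1-hydroxy-3-methyl-3-(triethylsilyloxy)butyl]benzoate F10. MeI and K2CO3 methylate only the phenol, giving the 2-methoxy compound F11, and Bu4NF as in step 17 gives 32.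

**Further compounds**
F1 | step 15 | 2-(trimethylsilyl)ethyl propiolate | C#CC(=O)OCC[Si](C)(C)C
F2 | step 15 | 2-(trimethylsilyl)ethyl 3-bromopropiolate | BrC#CC(=O)OCC[Si](C)(C)C
F3 | step 15 | 2-(trimethylsilyl)ethyl 6-bromo-3-[(1S)-1-(tert-butyldimethylsilyloxy)-3-methyl-3-(triethylsilyloxy)butyl]-2-hydroxybenzoate | Oc1c([C@@H](O[Si](C)(C)C(C)(C)C)CC(C)(C)O[Si](CC)(CC)CC)ccc(Br)c1C(=O)OCC[Si](C)(C)C
F4 | step 15 | 2-(trimethylsilyl)ethyl 6-bromo-3-[(1S)-1-(tert-butyldimethylsilyloxy)-3-methyl-3-(triethylsilyloxy)butyl]-2-methoxybenzoate | COc1c([C@@H](O[Si](C)(C)C(C)(C)C)CC(C)(C)O[Si](CC)(CC)CC)ccc(Br)c1C(=O)OCC[Si](C)(C)C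
F5 | step 14 | 2-(trimethylsilyl)ethyl 3,3-dichloroacrylate | ClC(Cl)=CC(=O)OCC[Si](C)(C)C
F6 | step 14 | 2-(trimethylsilyl)ethyl (Z)-3-(ArB-oxy)-3-chloroacrylate | C[Si](C)(C)CCOCOc1cc(C)cc(CO[Si](C)(C)C(C)(C)C)c1O/C(Cl)=C/C(=O)OCC[Si](C)(C)C
F7 | step 7 | (2R,3S)-2-ethenyl-3-hydroxy-5-methyl-5-(triethylsilyloxy)hexanoic acid | C=C[C@@H](C(=O)O)[C@@H](O)CC(C)(C)O[Si](CC)(CC)CC
F8 | step 7 | (5R,6S)-5-ethenyl-2,2-dimethyl-6-[2-methyl-2-(triethylsilyloxy)propyl]-1,3-dioxan-4-one | C=C[C@H]1C(=O)OC(C)(C)O[C@H]1CC(C)(C)O[Si](CC)(CC)CC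
F9 | step 7 | (4S)-5-ethenyl-2,2-dimethyl-4-[2-methyl-2-(triethylsilyloxy)propyl]-6-(trimethylsilyloxy)-4H-1,3-dioxine | C=CC1=C(O[Si](C)(C)C)OC(C)(C)O[C@H]1CC(C)(C)O[Si](CC)(CC)CC
F10 | step 7 | 2-(trimethylsilyl)ethyl 6-(ArB-oxy)-2-hydroxy-3-[(1S)-1-hydroxy-3-methyl-3-(triethylsilyloxy)butyl]benzoate | Oc1c([C@@H](O)CC(C)(C)O[Si](CC)(CC)CC)ccc(Oc2c(OCOCC[Si](C)(C)C)cc(C)cc2CO[Si](C)(C)C(C)(C)C)c1C(=O)OCC[Si](C)(C)C
F11 | step 7 | 2-(trimethylsilyl)ethyl 6-(ArB-oxy)-3-[(1S)-1-hydroxy-3-methyl-3-(triethylsilyloxy)butyl]-2-methoxybenzoate | COc1c([C@@H](O)CC(C)(C)O[Si](CC)(CC)CC)ccc(Oc2c(OCOCC[Si](C)(C)C)cc(C)cc2CO[Si](C)(C)C(C)(C)C)c1C(=O)OCC[Si](C)(C)C
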